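**Retrosynthetic overview**
1. Target 6 ⇒ the O1–C2 and C3–O(sulfate) bonds are made together in a sulfoxylative oxidative cyclisation of the sulfated 2'-hydroxychalcone 4 with peroxydisulfate.
2. 4 ⇒ chemoselective O-sulfation of the two non-chelated phenols of chalcone 3.
3. 3 ⇒ Claisen–Schmidt condensation of 2,4-dihydroxyacetophenone 1 with vanillin 2.
4. Ring order: rings A and B are bought; ring C (the 4-pyranone) is the only ring formed and is closed last.

Assumption: the target is a planar, achiral flavone with no stereocentre, so there is no enantiomer to control. Sulfate monoesters are drawn as free hydrogen sulfates, as in the target SMILES; in the flask they are handled as potassium salts (counter-ions not drawn) until the final H+ exchange.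

**Step 1**
Reactants: 1 2,4-dihydroxyacetophenone; 2 vanillin
Product: 3 homobutein, (E)-1-(2,4-dihydroxyphenyl)-3-(4-hydroxy-3-methoxyphenyl)prop-2-en-1-one
Conditions: HCl (g, sat.), EtOH, 0 °C → rt, 24 h
Reagents that add atoms: none
Why: Acid-catalysed Claisen–Schmidt (aldol) condensation needs no phenol protection because no deactivating phenolates form, and thermodynamic dehydration gives only the E-enone.

**Step 2**
Reactants: 3 homobutein
Product: 4 homobutein 4,4'-bis(hydrogen sulfate), (E)-chalcone with OSO3H at C4 of ring B and C4' of ring A and a free 2'-OH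
Conditions: SO3·pyridine (2.4 equiv), pyridine, 0 °C → rt, 6 h; then KOH/MeOH to pH 8, precipitate with acetone (dipotassium salt)
Reagents that add atoms: sulfur trioxide–pyridine complex, O=S(=O)([O-])[n+]1ccccc1
Why: Phenol O-sulfation with an SO3–amine complex takes the two free phenols, while the 2'-OH is locked in a six-membered hydrogen bond to the carbonyl (the same situation as the 5-OH of flavones, which standard sulfation leaves untouched).

**Step 3**
Reactants: 4 homobutein 4,4'-bis(hydrogen sulfate)
Product: 6 geraldol 3,7,4'-tris(hydrogen sulfate) = the target, via racemic trans-3-sulfooxyflavanone 5 (not isolated)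
Conditions: K2S2O8 (2.5 equiv), KOH (1 M aq., 6 equiv), H2O, Ar, 0 °C → rt, 12 h, then 45 °C, 2 h; H+-form cation-exchange resin, 0 °C, lyophilise
Reagents that add atoms: potassium peroxydisulfate, [K+].[K+].[O-]S(=O)(=O)OOS(=O)(=O)[O-]
Why: Proposed new method: a sulfoxylative Algar–Flynn–Oyamada cyclisation in which the 2'-phenoxide of 4 adds 6-endo to the enone (oxa-Michael, forming O1–C2) and the resulting flavanone C3 enolate attacks a peroxide oxygen of the peroxydisulfate dianion with loss of sulfate (the carbon-nucleophile/persulfate step of the Elbs oxidation), forming the C3–OSO3 bond directly to give trans-5; a second equivalent of peroxydisulfate then oxidises the C3 enolate of 5 by two electrons (second O-transfer followed by loss of KHSO4 across C2–C3, or electron transfer and H-abstraction by the sulfate radical anion), driven by aromatisation to the 4-pyranone, which erases the two transient racemic centres; the aryl sulfates already in place remove the phenolate deactivation of the enone and block Elbs oxidation at those positions, and peroxydisulfate, unlike HOO−, cannot epoxidise the enone, so the aurone pathway is closed; closest known reactions are the Algar–Flynn–Oyamada reaction (H2O2/NaOH) and the Elbs persulfate oxidation.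

**Compound list**
1 | 1-(2,4-dihydroxyphenyl)ethan-1-one (2,4-dihydroxyacetophenone) | CC(=O)c1ccc(O)cc1O | starting material
2 | 4-hydroxy-3-methoxybenzaldehyde (vanillin) | COc1cc(C=O)ccc1O | starting material
3 | (E)-1-(2,4-dihydroxyphenyl)-3-(4-hydroxy-3-methoxyphenyl)prop-2-en-1-one (homobutein) | COc1cc(/C=C/C(=O)c2ccc(O)cc2O)ccc1O | intermediate
4 | 4-[(E)-3-(2-hydroxy-4-sulfooxyphenyl)-3-oxoprop-1-enyl]-2-methoxyphenyl hydrogen sulfate (homobutein 4,4'-bis(hydrogen sulfate)) | COc1cc(/C=C/C(=O)c2ccc(OS(=O)(=O)O)cc2O)ccc1OS(=O)(=O)O | intermediate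
5 | racemic trans-2-(3-methoxy-4-sulfooxyphenyl)-4-oxochromane-3,7-diyl bis(hydrogen sulfate) (2,3-trans; the 2R,3R enantiomer is drawn) | COc1cc([C@H]2Oc3cc(OS(=O)(=O)O)ccc3C(=O)[C@@H]2OS(=O)(=O)O)ccc1OS(=O)(=O)O | intermediate
6 | 2-(3-methoxy-4-sulfooxyphenyl)-4-oxo-4H-chromene-3,7-diyl bis(hydrogen sulfate) (geraldol 3,7,4'-tris(hydrogen sulfate), achiral) | COc1cc(-c2oc3cc(OS(=O)(=O)O)ccc3c(=O)c2OS(=O)(=O)O)ccc1OS(=O)(=O)O | target

**Total step count:** 3. **Longest linear sequence:** 3.

**Steps most likely to fail**

1. Step 3 (the proposed new step). The second oxidation may stall at 5, the C3 sulfate may be lost by hydrolysis during aromatisation, or the remaining 2'-phenoxide may undergo slow Elbs oxidation on ring A. The fallback uses known chemistry and sets out from 4. A classical Algar–Flynn–Oyamada reaction (30% H2O2, 2 M NaOH, MeOH/H2O, 0 °C → rt) forms ring C with a free 3-OH and gives geraldol 7,4'-bis(hydrogen sulfate) F1; the aryl sulfates are inert to alkaline peroxide. The 3-OH of F1 is then sulfated by O–S bond formation (SO3·NMe3 in excess, Et3N, DMA, 65 °C, then H+ exchange), which comes back to the route at 6.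

2. Step 2. Over-sulfation at the chelated 2'-OH or incomplete sulfation would give salt mixtures that are hard to separate. The fallback sets out from 1 and 2 and sulfates each partner before the C–C bond is made. Vanillin with SO3·pyridine in pyridine gives vanillin 4-O-(hydrogen sulfate) F2. Compound 1 with 1.1 equiv SO3·pyridine gives 4-acetyl-3-hydroxyphenyl hydrogen sulfate F3, the chelated ortho-OH being spared. Base-mediated Claisen–Schmidt condensation of F2 and F3 (KOH aq./EtOH, rt) comes back to the route at 4; the condensation should be easier here because the aldehyde is no longer a phenolate.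

3. Step 1. Conversion may be low with the electron-rich aldehyde, and acid may cause partial cyclisation to the flavanone (which would still converge in step 3, since flavanone and chalcone equilibrate in KOH) or oligomerisation. The fallback sets out from 1 and 2 and uses protected partners under basic conditions. Compound 1 with MOMCl and K2CO3 in acetone gives 1-[2-hydroxy-4-(methoxymethoxy)phenyl]ethan-1-one F4. Compound 2 with MOMCl and iPr2NEt in CH2Cl2 gives 3-methoxy-4-(methoxymethoxy)benzaldehyde F5. Condensation with KOH (50% aq.) in EtOH at rt gives the bis-MOM chalcone F6. Removal of the MOM groups (3 M HCl, MeOH, 50 °C) comes back to the route at 3.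

**Further compounds**
F1 | step 3 | 3-hydroxy-2-(3-methoxy-4-sulfooxyphenyl)-4-oxo-4H-chromen-7-yl hydrogen sulfate (geraldol 7,4'-bis(hydrogen sulfate)) | COc1cc(-c2oc3cc(OS(=O)(=O)O)ccc3c(=O)c2O)ccc1OS(=O)(=O)O
F2 | step 2 | 4-formyl-2-methoxyphenyl hydrogen sulfate (vanillin 4-O-(hydrogen sulfate)) | COc1cc(C=O)ccc1OS(=O)(=O)O
F3 | step 2 | 4-acetyl-3-hydroxyphenyl hydrogen sulfate | CC(=O)c1ccc(OS(=O)(=O)O)cc1O
F4 | step 1 | 1-[2-hydroxy-4-(methoxymethoxy)phenyl]ethan-1-one | CC(=O)c1ccc(OCOC)cc1O
F5 | step 1 | 3-methoxy-4-(methoxymethoxy)benzaldehyde | COCOc1ccc(C=O)cc1OC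
F6 | step 1 | (E)-1-[2-hydroxy-4-(methoxymethoxy)phenyl]-3-[3-methoxy-4-(methoxymethoxy)phenyl]prop-2-en-1-one | COCOc1ccc(/C=C/C(=O)c2ccc(OCOC)cc2O)cc1OC
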